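Oxolane numbering: O1, C2 (aryl), C3 (aroyl), C4 (aroyl), C5 (aryl). Everything rests on reading the ring bond C2–C3 as a hidden aldol bond: C3 is the α-carbon of an exocyclic aryl ketone, C2 an O1-bound benzylic carbon at aldehyde oxidation level. The precursor is an open-chain syn-aldol of a symmetrical 1,4-diketone that already holds C4 and C5. In one operation its silyl ether condenses with a second aldehyde molecule to an O1=C2 oxocarbenium ion, which the tethered C3 enol silane captures; this closes the ring and sets C2 and C3. Carbonate-deactivated aryl groups keep the benzylic positions from ionising and are removed by hydrogenolysis.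

Key step: step 5

Remark on the structure: in this numbering the target is 2S,3R,4R,5R, with C2/C3 cis, C3/C4 trans, C4/C5 trans and C2/C5 cis.

Assumption: the (Z)-enolborinate carrying isopinocampheyl groups from (−)-α-pinene is taken to attack the re face of the aldehyde, as the mirror image of the si-face preference of the (+)-α-pinene series; should the sense prove opposite, the antipodal borane is used.

Step 1
Reactants: 1 2,4-dihydroxyacetophenone
Product: 2 1-[2,4-bis(benzyloxy)phenyl]ethan-1-one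
Conditions: BnBr (2.4 equiv), K2CO3, DMF, 70 °C
Reagents that add atoms: benzyl bromide, BrCc1ccccc1
Why: Williamson etherification in warm DMF should alkylate both phenols, including the hydrogen-bonded 2-OH, and creates no stereocentre.

Step 2
Reactants: 2 1-[2,4-bis(benzyloxy)phenyl]ethan-1-one (2 equiv)
Product: 4 1,4-bis[2,4-bis(benzyloxy)phenyl]butane-1,4-dione, via lithium enolate 3 (not isolated)
Conditions: LiN(iPr)2 (LDA), THF, −78 °C; CuCl2, DMF, −78 °C to rt
Reagents that add atoms: none
Why: Oxidative homocoupling of a methyl ketone lithium enolate with CuCl2 (Saegusa-type enolate dimerisation) should join the two α-carbons to the symmetrical 1,4-diketone, with no stereocentre formed.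

Step 3
Reactants: 5 4-hydroxybenzaldehyde
Product: 6 benzyl 4-formylphenyl carbonate
Conditions: CbzCl, Et3N, CH2Cl2, 0 °C
Reagents that add atoms: benzyl chloroformate, O=C(Cl)OCc1ccccc1
Why: O-acylation of the phenol should give an electron-poor aryl carbonate that later suppresses benzylic ionisation at C5 and C2 and is cleaved by hydrogenolysis.

Step 4
Reactants: 4 1,4-bis[2,4-bis(benzyloxy)phenyl]butane-1,4-dione; 6 benzyl 4-formylphenyl carbonate
Product: 9 (2R)-1,4-bis[2,4-bis(benzyloxy)phenyl]-2-[(R)-(4-{[(benzyloxy)carbonyl]oxy}phenyl)(hydroxy)methyl]butane-1,4-dione, via enolborinate 7 (not isolated), via boron aldolate 8 (not isolated)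
Conditions: (+)-Ipc2BOTf (from (−)-α-pinene, 1.05 equiv), iPr2NEt, CH2Cl2, −78 °C; 6, −78 to −20 °C; 8-hydroxyquinoline, Et2O–MeOH, rt
Reagents that add atoms: none
Why: Paterson aldol, in which the (Z)-enolborinate reacts through a Zimmerman–Traxler chair to give the syn aldol, the isopinocampheyl groups direct re-face attack on the aldehyde and so set both C4 (R) and C5 (R), and the non-oxidative work-up spares the aryl carbonate.

Step 5
Reactants: 9 (2R)-1,4-bis[2,4-bis(benzyloxy)phenyl]-2-[(R)-(4-{[(benzyloxy)carbonyl]oxy}phenyl)(hydroxy)methyl]butane-1,4-dione; 6 benzyl 4-formylphenyl carbonate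
Product: 12 [(2S,3R,4R,5R)-2,5-bis(4-{[(benzyloxy)carbonyl]oxy}phenyl)oxolane-3,4-diyl]bis{[2,4-bis(benzyloxy)phenyl]methanone}, via bis-silyl compound 10 (not isolated), via oxocarbenium triflate 11 (not isolated)
Conditions: iPr2NEt (2.4 equiv), Me3SiOTf (2.2 equiv), CH2Cl2, −78 to 0 °C; then 6 (1.2 equiv), Me3SiOTf (0.3 equiv), −78 °C; pyridine quench at −78 °C
Reagents that add atoms: none
Why: Soft enolisation should silylate the C5 hydroxyl and convert the CH2 ketone, in preference to the more hindered CH ketone, into the C3 enol silane 10; Me3SiOTf then condenses the silyl ether with aldehyde 6 (silyl-modified, Noyori/Markó-type oxocarbenium formation) to the (E)-oxocarbenium ion 11, which the tethered enol silane attacks at C2 in an intramolecular Mukaiyama aldol (Prins-type) addition, after which loss of the silyl group regenerates Me3SiOTf. The closest known reaction types are silyl-modified Sakurai and Mukaiyama additions to in situ oxocarbenium ions and the identical enolate-to-oxocarbenium closure that ends the Lewis-acid ring contraction of 4,5-dihydro-1,3-dioxepines and the aldehyde/donor–acceptor cyclopropane annulation to 3-acyl oxolanes. The oxolane closes in the 5-(enolexo)-endo-trig mode, endo to the O1=C2 bond. C2 is controlled by the (E)-oxocarbenium geometry in an envelope transition state with the C5 aryl pseudo-equatorial, which should give the 2,5-cis relationship; C3 is controlled by the C4 stereocentre, the exocyclic enol carbon adding synclinal and staggered away from the pseudo-equatorial C4 aroyl, which should give 3,4-trans and therefore 2,3-cis, the kinetic cis outcome of this closure at −78 °C. The step needs chemoselectivity for oxocarbenium formation at the tethered oxygen over intermolecular aldol addition, lactol or dihydrofuran formation and benzylic ionisation. This is secured by masking the C3 ketone as its enol silane before the aldehyde is added, by the low temperature at which Me3SiOTf does not promote direct aldehyde aldol addition, and by the carbonate-deactivated aryl rings.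

Step 6
Reactants: 12 [(2S,3R,4R,5R)-2,5-bis(4-{[(benzyloxy)carbonyl]oxy}phenyl)oxolane-3,4-diyl]bis{[2,4-bis(benzyloxy)phenyl]methanone}
Product: 13 [(2S,3R,4R,5R)-2,5-bis(4-hydroxyphenyl)oxolane-3,4-diyl]bis[(2,4-dihydroxyphenyl)methanone] (CNP0237262.2)
Conditions: H2 (1 atm), Pd/C (10 wt %), EtOAc–MeOH, rt
Reagents that add atoms: none
Why: Hydrogenolysis should cleave the four aryl benzyl ethers and the two benzyl carbonates (with loss of CO2) faster than the ring benzylic C–O bonds, under neutral conditions that do not epimerise C3 and C4, both of which are α to ketones.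

Compound list
1 | 2,4-dihydroxyacetophenone | CC(=O)c1ccc(O)cc1O | starting material
2 | 1-[2,4-bis(benzyloxy)phenyl]ethan-1-one | CC(=O)c1ccc(OCc2ccccc2)cc1OCc1ccccc1 | intermediate
3 | lithium enolate of 2 | [Li]OC(=C)c1ccc(OCc2ccccc2)cc1OCc1ccccc1 | intermediate
4 | 1,4-bis[2,4-bis(benzyloxy)phenyl]butane-1,4-dione | O=C(CCC(=O)c1ccc(OCc2ccccc2)cc1OCc1ccccc1)c1ccc(OCc2ccccc2)cc1OCc1ccccc1 | intermediate
5 | 4-hydroxybenzaldehyde | O=Cc1ccc(O)cc1 | starting material
6 | benzyl 4-formylphenyl carbonate | O=Cc1ccc(OC(=O)OCc2ccccc2)cc1 | intermediate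
7 | (Z)-enol diisopinocampheylborinate of 4 (isopinocampheyl groups from (−)-α-pinene) | O=C(c1ccc(OCc2ccccc2)cc1OCc1ccccc1)C/C=C(\OB([C@H]1C[C@H]2C[C@@H]([C@@H]1C)C2(C)C)[C@H]1C[C@H]2C[C@@H]([C@@H]1C)C2(C)C)c1ccc(OCc2ccccc2)cc1OCc1ccccc1 | intermediate
8 | O-diisopinocampheylboryl aldolate of 9 | O=C(c1ccc(OCc2ccccc2)cc1OCc1ccccc1)C[C@@H](C(=O)c1ccc(OCc2ccccc2)cc1OCc1ccccc1)[C@H](c1ccc(OC(=O)OCc2ccccc2)cc1)OB([C@H]1C[C@H]2C[C@@H]([C@@H]1C)C2(C)C)[C@H]1C[C@H]2C[C@@H]([C@@H]1C)C2(C)C | intermediate
9 | (2R)-1,4-bis[2,4-bis(benzyloxy)phenyl]-2-[(R)-(4-{[(benzyloxy)carbonyl]oxy}phenyl)(hydroxy)methyl]butane-1,4-dione (syn aldol) | O=C(c1ccc(OCc2ccccc2)cc1OCc1ccccc1)C[C@@H](C(=O)c1ccc(OCc2ccccc2)cc1OCc1ccccc1)[C@H](c1ccc(OC(=O)OCc2ccccc2)cc1)O | intermediate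
10 | C5 trimethylsilyl ether and (Z)-C3 trimethylsilyl enol ether of 9 | C[Si](C)(C)O/C(c1ccc(OCc2ccccc2)cc1OCc1ccccc1)=C\[C@@H](C(=O)c1ccc(OCc2ccccc2)cc1OCc1ccccc1)[C@H](c1ccc(OC(=O)OCc2ccccc2)cc1)O[Si](C)(C)C | intermediate
11 | (E)-O1=C2 oxocarbenium triflate formed from 10 and 6 | C[Si](C)(C)O/C(c1ccc(OCc2ccccc2)cc1OCc1ccccc1)=C\[C@@H](C(=O)c1ccc(OCc2ccccc2)cc1OCc1ccccc1)[C@H](c1ccc(OC(=O)OCc2ccccc2)cc1)/[O+]=C/c1ccc(OC(=O)OCc2ccccc2)cc1.[O-]S(=O)(=O)C(F)(F)F | intermediate
12 | [(2S,3R,4R,5R)-2,5-bis(4-{[(benzyloxy)carbonyl]oxy}phenyl)oxolane-3,4-diyl]bis{[2,4-bis(benzyloxy)phenyl]methanone} | O=C(c1ccc(OCc2ccccc2)cc1OCc1ccccc1)[C@@H]1[C@@H](C(=O)c2ccc(OCc3ccccc3)cc2OCc2ccccc2)[C@H](c2ccc(OC(=O)OCc3ccccc3)cc2)O[C@@H]1c1ccc(OC(=O)OCc2ccccc2)cc1 | intermediate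
13 | [(2S,3R,4R,5R)-2,5-bis(4-hydroxyphenyl)oxolane-3,4-diyl]bis[(2,4-dihydroxyphenyl)methanone] | O=C(c1ccc(O)cc1O)[C@@H]1[C@@H](C(=O)c2ccc(O)cc2O)[C@H](c2ccc(O)cc2)O[C@@H]1c1ccc(O)cc1 | target

Total step count: 6. Longest linear sequence: 5 steps (steps 1, 2, 4, 5, 6).

Steps most likely to fail

1. Step 5. The enol silane may add to the free aldehyde intermolecularly before the oxocarbenium ion is formed at the tethered oxygen. The C4 ketone oxygen may capture the cation. The new C3 centre may epimerise through ring opening and reclosure if the mixture warms.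
   Fallback (sets out from 9, returns at 13): the same bond is closed by oxidative C–H cleavage instead of aldehyde condensation.
   - 9 is O-alkylated with 4-(benzyloxy)benzyl 2,2,2-trichloroacetimidate (Sc(OTf)3 cat., toluene, 0 °C) to the electron-rich 4-(benzyloxy)benzyl ether F1.
   - Kinetic enolisation at the CH2 ketone (LiN(SiMe3)2, THF, −78 °C; Ac2O) should give the (Z)-enol acetate F2.
   - DDQ (2,6-dichloropyridine, LiClO4, 4 Å molecular sieves, 1,2-dichloroethane, rt) should abstract hydride only from the 4-(benzyloxy)benzyl CH2, because the C5 aryl is carbonate-deactivated. The enol acetate closes C2–C3 on the resulting oxocarbenium ion to the oxolane with a benzyl ether on the C2 aryl F3.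
   - Hydrogenolysis as in step 6 should give 13.

2. Step 4. Facial control by the isopinocampheyl groups may be insufficient for this hindered aryl ketone enolate. Bis-enolisation of the symmetrical diketone or retro-aldol cleavage on work-up may lower the selectivity.
   Fallback (sets out from 4, returns at 9): the stereocontrol is moved from the boron ligands to a chiral Lewis-base catalyst.
   - 4 is mono-enolised (LiN(SiMe3)2, THF, −78 °C; Me3SiCl) to the (Z)-mono(trimethylsilyl) enol ether F4.
   - Trans-silylation (SiCl4, Hg(OAc)2 cat., CH2Cl2) gives the (Z)-trichlorosilyl enolate F5.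
   - Aldol addition to 6 is catalysed by a chiral stilbenediamine-derived phosphoramide (10 mol %, CH2Cl2, −78 °C; aqueous NaHCO3), using the catalyst enantiomer that delivers re-face attack. The syn-selective addition of the (Z)-enolate should give 9.

3. Step 6. Over-reduction may occur, either by hydrogenolysis of the ring benzylic C–O bonds at C2 and C5 or by reduction of the aryl ketones.
   Fallback (sets out from 12, returns at 13): Lewis-acid debenzylation with a cation scavenger (BCl3, pentamethylbenzene, CH2Cl2, −78 °C; MeOH quench) should remove the benzyl ethers and benzyl carbonates without hydrogen and without base.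

Further compounds
F1 | step 5 | (2R)-1,4-bis[2,4-bis(benzyloxy)phenyl]-2-[(R)-{[4-(benzyloxy)benzyl]oxy}(4-{[(benzyloxy)carbonyl]oxy}phenyl)methyl]butane-1,4-dione | O=C(c1ccc(OCc2ccccc2)cc1OCc1ccccc1)C[C@@H](C(=O)c1ccc(OCc2ccccc2)cc1OCc1ccccc1)[C@H](c1ccc(OC(=O)OCc2ccccc2)cc1)OCc1ccc(OCc2ccccc2)cc1
F2 | step 5 | (Z)-enol acetate of F1 at the CH2 ketone | CC(=O)O/C(c1ccc(OCc2ccccc2)cc1OCc1ccccc1)=C\[C@@H](C(=O)c1ccc(OCc2ccccc2)cc1OCc1ccccc1)[C@H](c1ccc(OC(=O)OCc2ccccc2)cc1)OCc1ccc(OCc2ccccc2)cc1
F3 | step 5 | {(2S,3R,4R,5R)-2-[4-(benzyloxy)phenyl]-5-(4-{[(benzyloxy)carbonyl]oxy}phenyl)oxolane-3,4-diyl}bis{[2,4-bis(benzyloxy)phenyl]methanone} | O=C(c1ccc(OCc2ccccc2)cc1OCc1ccccc1)[C@@H]1[C@@H](C(=O)c2ccc(OCc3ccccc3)cc2OCc2ccccc2)[C@H](c2ccc(OC(=O)OCc3ccccc3)cc2)O[C@@H]1c1ccc(OCc2ccccc2)cc1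
F4 | step 4 | (Z)-1,4-bis[2,4-bis(benzyloxy)phenyl]-4-[(trimethylsilyl)oxy]but-3-en-1-one | C[Si](C)(C)O/C(c1ccc(OCc2ccccc2)cc1OCc1ccccc1)=C\CC(=O)c1ccc(OCc2ccccc2)cc1OCc1ccccc1
F5 | step 4 | (Z)-1,4-bis[2,4-bis(benzyloxy)phenyl]-4-[(trichlorosilyl)oxy]but-3-en-1-one | Cl[Si](Cl)(Cl)O/C(c1ccc(OCc2ccccc2)cc1OCc1ccccc1)=C\CC(=O)c1ccc(OCc2ccccc2)cc1OCc1ccccc1
F0 | step 6 | none | none
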